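## Analysis of the target

- The target 11 is a flavone: benzene ring A is fused to a 4-pyranone ring C (O1, C2, C3, C4, C4a, C8a), and aryl ring B sits on C2.
- It has no stereocentre, so the whole problem is the oxygenation pattern: OMe on C3; OH on C6 and OMe on C7 of ring A; OMe on C2' and C4' and OH on C5' of ring B.
- Each free phenol lies para to another ring oxygen (C6–OH to O1, C5'–OH to the C2'–OMe). Both are hydroquinone monoether units, and their phenoxides oxidise readily in air.
- The pyranone is opened by hot hydroxide. The methyl ethers can be lost to strong Lewis or protic acids, most easily the one on C3 next to the C4 carbonyl.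
- The difficulty is to assemble a hexa-oxygenated flavone with the 3-methoxy group in place and to finish with exactly two hydroxyls free, in few steps.
- The strategy rests on one feature: ring A (C4a, C8a–O1, C7–OMe, C6–OH) and ring B (C1', C2'–OMe, C4'–OMe, C5'–OH) are the same 5-hydroxy-2,4-dioxygenated phenyl unit. They differ only in that the ortho oxygen of ring A is O1 of ring C, while that of ring B keeps its methyl group.
- The two aryl units are joined through C4–C3(OMe)–C2, which at the diketone oxidation level is a methoxymalonyl unit. The carbon skeleton therefore has a hidden twofold symmetry about C3.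

## Retrosynthetic reasoning

**11 back to 10.** The two free hydroxyls are disconnected at their O–acyl bonds to the bis-pivalate 10. Both hydroxyls are the same position of the same aryl unit, so one protecting operation on one phenol covers both. The pivalate is chosen because it should survive a Lewis acid and a strong protic acid, it makes its own ring slightly less nucleophilic without redirecting substitution, and it falls to mild basic alcoholysis that leaves the pyranone and the methyl ethers alone.

**10 back to 8.** Ring C is opened at the O1–C2 bond and a methyl group is put back on O1. This gives the open-chain 2-methoxy-1,3-diketone 8, in which both aryl groups are identical. What is gained is symmetry: either aryl ketone of 8 can become ring A, and both choices lead to 10. The forward reaction has to make the ortho methoxy oxygen attack the far carbonyl, lose its methyl to a nucleophilic counter-ion and lose water, passing through the cyclic hemiketal 9. It can happen only once, because after closure C4 is a vinylogous ester carbonyl held trans to ring B across C2=C3, out of reach of the C2' methoxy group.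

**8 back to 3 (twice) and 6.** The two aryl–carbonyl bonds, C4a–C4 and C1'–C2, are cut. They are equivalent by symmetry, and in each the aryl carbon is C5 of the aryl pivalate 3, the position para to one methoxy group and ortho to the other and so the most nucleophilic carbon of that ring. The three-carbon unit arrives as the dichloride 6 with the C3 methoxy group already attached, so no oxidation at C3 is needed later. Cutting C2–C3 or C3–C4 instead would need two different, separately functionalised aryl building blocks and would not use the symmetry. The forward reaction is a two-directional Friedel–Crafts acylation through the mono-acylated intermediate 7. It must be selective for C5 and must acylate a second arene before 7 can react with itself.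

**3 back to 1 and 2; 6 back to 5 and 4.** The ester O–C(=O) bond of 3 is cut to the phenol 1 and the acid chloride 2. The dichloride 6 comes from the diacid 5, and 5 from saponification of the diester 4. These are routine operations, so the risk of the route sits in the double acylation.

## Alternatives that were turned down

**Alternative 1: a methoxymethylene ylide as the C3 unit.**
- Disconnection: C3–C4 and C2=C3. C3 and its methoxy group come from (methoxymethylene)triphenylphosphorane A3. Rings A and B arrive joined as the O-aroyl salicyloyl chloride A2, whose ester oxygen is already O1.
- Forward key step: A3 is C-acylated by the acid chloride of A2 (C3–C4), a second equivalent of A3 acts as base, and the phosphorane carbon then olefinates the neighbouring aryl ester carbonyl (C2=C3). This closes ring C to the dibenzyl flavone A1, and hydrogenolysis of A1 would give 11.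
- For: O1 is fixed from the start by the ester, so no methyl ether has to be cleaved selectively and no strong acid is needed. On that point it is stronger than the chosen route. Ring C and the 3-methoxy group form in one flask, and ester olefination is an established chromone ring closure. It would also serve flavones whose two aryl rings differ.
- Against: A2 needs a ring A salicylic acid and a ring B benzoic acid, each a tetrasubstituted arene that must be carboxylated, benzylated and then coupled, so the symmetry is unused and the step count roughly doubles. A3 is a basic, non-stabilised ylide that must choose the acid chloride over the aryl ester of A2, and attack at the ester cuts the molecule in two. After acylation the ylide is stabilised, carries a methoxy group and must attack a hindered, electron-rich ester.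
- Comparison: the chosen route makes both aryl–carbonyl bonds in one step from one arene without strong base. It gives up the certainty about O1 and replaces it with a ring closure that symmetry makes unambiguous.

**Alternative 2: building ring A by cyclobutenone ring expansion.**
- Disconnection: the C4a–C8a bond of ring A, from the 4-alkenyl-4-hydroxycyclobutenone A5.
- Forward key step: on heating, A5 undergoes four-electron ring opening, the ketene carbon (C8a) bonds to the alkene terminus (C4a) in a six-electron electrocyclisation, and tautomerisation gives the hydroquinone A4, which carries the masked methoxyacetyl side chain.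
- For: the substitution pattern of ring A is written into A5, and the conditions are neutral. A4 has a free hydroxyl ortho to the masked acyl group, ready to become O1, so no demethylation is needed. It is stronger there.
- Against: ring A is a plain 1,2,4-trioxygenated benzene that aromatic substitution handles directly, so the key step builds what can be bought. Rings C and B are left untouched. After A4 the two hydroxyls must be told apart, the ketal removed and ring C built by acylation with a ring B acid and cyclisation. A5 itself needs a squarate-type cyclobutenedione, removal of one of its oxygens (C8 carries hydrogen) and an alkenyl-metal reagent carrying the ketal. A4 is an air-sensitive hydroquinone.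
- Comparison: the chosen route is about half as long and spends its key step on the bonds that actually join the three rings.

**Alternative 3: carbene-catalysed acyl-anion closure to the flavonol.**
- Disconnection: C3–C4. C4 is the aldehyde carbon and C3 the ester carbon of the aryloxy arylacetate A7, in which the O1–C2 ether bond already exists.
- Forward key step: the carbene A8 adds to the aldehyde of A7, the resulting acyl-anion equivalent attacks the ester carbonyl in a 6-exo closure with expulsion of the ester alkoxide, and the 3,4-dione enolises to the flavonol A6. O-Methylation of A6 gives A1, and hydrogenolysis would then give 11.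
- For: the step is catalytic and close to neutral, and O1 is fixed by the ether. A6 has a free 3-hydroxyl for making analogues, which the chosen route does not offer.
- Against: an unactivated methyl ester is a poor acceptor for a carbene-derived acyl anion. The C2–H of A7 is acidic (next to the ester, benzylic, on an aryloxy carbon), and the base that generates A8 can instead drive an intramolecular aldol onto the aldehyde, a five-membered closure toward a benzofuran. A7 needs a ring A salicylaldehyde and a labile, electron-rich benzylic halide of the ring B arylacetate. The 3-hydroxyl then costs a methylation and the benzyl ethers a hydrogenolysis.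
- Comparison: the chosen route installs the 3-methoxy group with the C3 unit, uses one aryl building block instead of two, and is several steps shorter.

Key step: step 4

Assumption: 1, 2 and 4 are taken as purchasable, and 6 is treated as a compound that tolerates neither distillation nor storage, so it is carried crude into step 4 on the day it is made.

## Route

**Step 1**
Reactants: 1 2,4-dimethoxyphenol; 2 pivaloyl chloride (2,2-dimethylpropanoyl chloride)
Product: 3 2,4-dimethoxyphenyl pivalate (2,4-dimethoxyphenyl 2,2-dimethylpropanoate)
Conditions: Et3N (1.5 equiv), DMAP (5 mol%), CH2Cl2, 0 °C to rt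
Reagents that add atoms: none
Why: O-acylation of a phenol by an acid chloride with nucleophilic catalysis by DMAP; the phenol oxygen is the only nucleophile in 1 and the hindered acyl group does not migrate.

**Step 2**
Reactants: 4 dimethyl methoxymalonate (dimethyl 2-methoxypropanedioate)
Product: 5 methoxymalonic acid (2-methoxypropanedioic acid)
Conditions: NaOH (2.2 equiv), H2O/MeOH, 0 °C to rt; then HCl (aq) to pH 1 at 0 °C, EtOAc extraction, evaporation below 30 °C
Reagents that add atoms: sodium hydroxide, [Na+].[OH-]
Why: Saponification of an unhindered diester by acyl–oxygen cleavage; acidification in the cold and evaporation without heating should keep the malonic acid from decarboxylating.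

**Step 3**
Reactants: 5 methoxymalonic acid
Product: 6 methoxymalonyl dichloride (2-methoxypropanedioyl dichloride)
Conditions: (COCl)2 (3 equiv), DMF (cat.), CH2Cl2, 0 °C to rt; volatiles removed, used crude at once
Reagents that add atoms: oxalyl chloride, O=C(Cl)C(=O)Cl
Why: Acid chloride formation through the chloroiminium (Vilsmeier) salt generated from oxalyl chloride and DMF; all by-products are gases, so evaporation should leave 6 ready for use without heating.

**Step 4**
Reactants: 3 2,4-dimethoxyphenyl pivalate (2.4 equiv); 6 methoxymalonyl dichloride (1 equiv)
Product: 8 1,3-bis[2,4-dimethoxy-5-(pivaloyloxy)phenyl]-2-methoxypropane-1,3-dione, via keto acid chloride 7 (not isolated)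
Conditions: SnCl4 (2.5 equiv), CH2Cl2, 6 added slowly at −30 °C, then 0 °C; ice/1 M HCl
Reagents that add atoms: none
Why: This is a two-directional Friedel–Crafts acylation in which SnCl4 ionises one C–Cl bond of 6 to an acylium ion pair that is attacked by C5 of 3, and loss of the proton from the arenium ion gives the keto acid chloride 7. The remaining acyl chloride of 7 is activated in the same way and acylates C5 of a second molecule of 3, so that the two aryl–carbonyl bonds (C4a–C4 and C1'–C2 of the flavone) are made in one flask. The closest known reaction types are the diacylation of activated arenes with malonyl dichlorides to 1,3-diaryl-1,3-diketones and the acylation of phenol ethers with methoxyacetyl chloride. No ring is closed and no stereocentre is formed, because the methoxy-bearing carbon of 8 carries two identical aroyl groups. The step needs C5 to react in preference to C3 and C6, which the substrate secures since C5 is para to one methoxy group and ortho to the other, C3 is crowded between two methoxy groups, and C6 is meta to both and ortho to the ester. It also needs the second intermolecular acylation to outrun closure of 7 onto its own ortho methoxy oxygen and loss of HCl or carbon monoxide from the acyl unit, which excess 3, slow addition of 6, a mild Lewis acid and low temperature are meant to secure. The first aroyl group deactivates its own ring, so each arene should be acylated only once, and the pivalate should be inert to SnCl4 at this temperature.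

**Step 5**
Reactants: 8 1,3-bis[2,4-dimethoxy-5-(pivaloyloxy)phenyl]-2-methoxypropane-1,3-dione
Product: 10 2-[2,4-dimethoxy-5-(pivaloyloxy)phenyl]-3,7-dimethoxy-4-oxo-4H-chromen-6-yl pivalate, via cyclic hemiketal 9 (not isolated)
Conditions: HBr (33% in AcOH, 4 equiv), AcOH, rt to 50 °C; ice-water
Reagents that add atoms: none
Why: Demethylative cyclodehydration of an ortho-methoxyaryl 1,3-diketone, the acid-mediated form of the diketone-to-flavone closure: an ortho methoxy oxygen adds 6-exo to the protonated far carbonyl, bromide removes the methyl group from the oxonium ion to give hemiketal 9, and acid-catalysed loss of water forms the pyranone. The two aryl ketones of 8 are equivalent, so either mode of closure gives 10, and a second closure is impossible because the ring B methoxy group cannot reach C4.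

**Step 6**
Reactants: 10 2-[2,4-dimethoxy-5-(pivaloyloxy)phenyl]-3,7-dimethoxy-4-oxo-4H-chromen-6-yl pivalate
Product: 11 6,5'-dihydroxy-3,7,2',4'-tetramethoxyflavone
Conditions: K2CO3 (3 equiv), degassed MeOH, rt, Ar; then HCl (aq) to pH 4
Reagents that add atoms: none
Why: Base-mediated methanolysis (transesterification) of aryl esters, which works even for pivalates because phenoxide is a good leaving group; the pyranone and the methyl ethers should be inert to carbonate, and air is excluded because the electron-rich phenoxides oxidise.

## Compound list

1 | 2,4-dimethoxyphenol | COc1ccc(O)c(OC)c1 | starting material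
2 | pivaloyl chloride (2,2-dimethylpropanoyl chloride) | CC(C)(C)C(Cl)=O | starting material
3 | 2,4-dimethoxyphenyl pivalate | COc1ccc(OC(=O)C(C)(C)C)c(OC)c1 | intermediate
4 | dimethyl methoxymalonate | COC(C(=O)OC)C(=O)OC | starting material
5 | methoxymalonic acid | COC(C(=O)O)C(=O)O | intermediate
6 | methoxymalonyl dichloride | COC(C(Cl)=O)C(Cl)=O | intermediate
7 | 3-[2,4-dimethoxy-5-(pivaloyloxy)phenyl]-2-methoxy-3-oxopropanoyl chloride (racemic, formed in the flask, not isolated) | COC(C(Cl)=O)C(=O)c1cc(OC(=O)C(C)(C)C)c(OC)cc1OC | intermediate
8 | 1,3-bis[2,4-dimethoxy-5-(pivaloyloxy)phenyl]-2-methoxypropane-1,3-dione | COC(C(=O)c1cc(OC(=O)C(C)(C)C)c(OC)cc1OC)C(=O)c1cc(OC(=O)C(C)(C)C)c(OC)cc1OC | intermediate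
9 | 2-[2,4-dimethoxy-5-(pivaloyloxy)phenyl]-2-hydroxy-3,7-dimethoxy-4-oxochroman-6-yl pivalate (cyclic hemiketal, mixture of diastereomers, formed in the flask, not isolated) | COc1cc(OC)c(C2(O)Oc3cc(OC)c(OC(=O)C(C)(C)C)cc3C(=O)C2OC)cc1OC(=O)C(C)(C)C | intermediate
10 | 2-[2,4-dimethoxy-5-(pivaloyloxy)phenyl]-3,7-dimethoxy-4-oxo-4H-chromen-6-yl pivalate | COc1cc(OC)c(-c2oc3cc(OC)c(OC(=O)C(C)(C)C)cc3c(=O)c2OC)cc1OC(=O)C(C)(C)C | intermediate
11 | 6,5'-dihydroxy-3,7,2',4'-tetramethoxyflavone | COc1cc(OC)c(-c2oc3cc(OC)c(O)cc3c(=O)c2OC)cc1O | target

## Step count and least certain steps

Total step count: 6. Longest linear sequence: 5 steps (steps 2, 3, 4, 5 and 6, from 4). The arene branch from 1 runs through 4 steps (1, 4, 5 and 6).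

**Step 4 (key step).**
- What may go wrong: the second acylation may stall because 7 binds the tin centre through its keto and acyl chloride oxygens. That leaves time for 7 to close onto its own ortho methoxy oxygen with loss of the methyl group (the pathway to a 4-hydroxycoumarin). The α-methoxy acylium ion may also lose carbon monoxide, so that the arene is alkylated by an oxocarbenium ion instead of being acylated.
- Fallback, from 3 back to 8, with the two aryl–carbonyl bonds made one at a time from the same arene:
  - Acylation of 3 with methoxyacetyl chloride and SnCl4 in CH2Cl2 at 0 °C should give 5-(methoxyacetyl)-2,4-dimethoxyphenyl pivalate F1.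
  - Rieche formylation of a second portion of 3 with dichloromethyl methyl ether and TiCl4 in CH2Cl2 at −10 °C should give 5-formyl-2,4-dimethoxyphenyl pivalate F2.
  - The lithium enolate of F1 (LiN(SiMe3)2, THF, −78 °C) is added to F2 in an aldol reaction to give 3-hydroxy-2-methoxy-1,3-bis[2,4-dimethoxy-5-(pivaloyloxy)phenyl]propan-1-one F3 as a mixture of diastereomers.
  - Oxidation of F3 with Dess–Martin periodinane in CH2Cl2 removes both stereocentres and rejoins the route at 8.

**Step 5.**
- What may go wrong: ether cleavage may run beyond the one ortho methyl group, most easily at the C3 methoxy group next to the C4 carbonyl of the product, or at both ortho methyl groups before the ring closes. If water is present, the 2-substituted diketone may fragment by an acid-induced retro-Claisen cleavage. Partial acidolysis of the pivalates would do no harm, since step 6 removes them.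
- Fallback, from 8 back to 10, separating the two events:
  - One equivalent of BCl3 in CH2Cl2 at −78 to −20 °C, directed by chelation between a ketone oxygen and its ortho methoxy group, should cleave a single aryl methyl ether. This gives 1-[2-hydroxy-4-methoxy-5-(pivaloyloxy)phenyl]-3-[2,4-dimethoxy-5-(pivaloyloxy)phenyl]-2-methoxypropane-1,3-dione F4, the open-chain tautomer of 9.
  - Catalytic H2SO4 in AcOH at rt to 50 °C, the usual closing step of the diketone route to flavones, then cyclises and dehydrates F4 through 9 to 10 without any bromide present.

**Step 3.**
- What may go wrong: decarboxylation of the malonic acid on activation; loss of HCl from 6 to a chlorocarbonyl ketene that oligomerises on concentration; C-formylation at the acidic C–H by the chloroiminium catalyst.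
- Fallback, from 3 back to 8, avoiding 5 and 6 by introducing the C3 methoxy group after the double acylation:
  - Two equivalents of 3 are acylated with purchased malonyl dichloride under the conditions of step 4 to give 1,3-bis[2,4-dimethoxy-5-(pivaloyloxy)phenyl]propane-1,3-dione F5.
  - Diazo transfer from 4-acetamidobenzenesulfonyl azide with Et3N in MeCN gives 2-diazo-1,3-bis[2,4-dimethoxy-5-(pivaloyloxy)phenyl]propane-1,3-dione F6.
  - O–H insertion of the carbenoid generated from F6 with Rh2(OAc)4 (2 mol%) into methanol, used in large excess in CH2Cl2, gives 8.

## Further compounds

F1 | step 4 | 5-(methoxyacetyl)-2,4-dimethoxyphenyl pivalate | COCC(=O)c1cc(OC(=O)C(C)(C)C)c(OC)cc1OC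
F2 | step 4 | 5-formyl-2,4-dimethoxyphenyl pivalate | O=Cc1cc(OC(=O)C(C)(C)C)c(OC)cc1OC
F3 | step 4 | 3-hydroxy-2-methoxy-1,3-bis[2,4-dimethoxy-5-(pivaloyloxy)phenyl]propan-1-one (mixture of diastereomers) | COC(C(O)c1cc(OC(=O)C(C)(C)C)c(OC)cc1OC)C(=O)c1cc(OC(=O)C(C)(C)C)c(OC)cc1OC
F4 | step 5 | 1-[2-hydroxy-4-methoxy-5-(pivaloyloxy)phenyl]-3-[2,4-dimethoxy-5-(pivaloyloxy)phenyl]-2-methoxypropane-1,3-dione (racemic) | COC(C(=O)c1cc(OC(=O)C(C)(C)C)c(OC)cc1O)C(=O)c1cc(OC(=O)C(C)(C)C)c(OC)cc1OC
F5 | step 3 | 1,3-bis[2,4-dimethoxy-5-(pivaloyloxy)phenyl]propane-1,3-dione | O=C(CC(=O)c1cc(OC(=O)C(C)(C)C)c(OC)cc1OC)c1cc(OC(=O)C(C)(C)C)c(OC)cc1OC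
F6 | step 3 | 2-diazo-1,3-bis[2,4-dimethoxy-5-(pivaloyloxy)phenyl]propane-1,3-dione | [N-]=[N+]=C(C(=O)c1cc(OC(=O)C(C)(C)C)c(OC)cc1OC)C(=O)c1cc(OC(=O)C(C)(C)C)c(OC)cc1OC
A1 | alternative 1 | 6-(benzyloxy)-2-[5-(benzyloxy)-2,4-dimethoxyphenyl]-3,7-dimethoxy-4H-chromen-4-one | COc1cc(OC)c(-c2oc3cc(OC)c(OCc4ccccc4)cc3c(=O)c2OC)cc1OCc1ccccc1
A2 | alternative 1 | 5-(benzyloxy)-2-{[5-(benzyloxy)-2,4-dimethoxybenzoyl]oxy}-4-methoxybenzoyl chloride | COc1cc(OC(=O)c2cc(OCc3ccccc3)c(OC)cc2OC)c(C(Cl)=O)cc1OCc1ccccc1
A3 | alternative 1 | (methoxymethylene)triphenylphosphorane | COC=P(c1ccccc1)(c1ccccc1)c1ccccc1
A4 | alternative 2 | 2-(2,5-dihydroxy-4-methoxyphenyl)-2-(methoxymethyl)-1,3-dioxolane | COCC1(OCCO1)c1cc(O)c(OC)cc1O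
A5 | alternative 2 | 4-hydroxy-3-methoxy-4-{(E)-2-[2-(methoxymethyl)-1,3-dioxolan-2-yl]ethenyl}cyclobut-2-en-1-one (racemic) | COCC1(OCCO1)/C=C/C1(O)C(OC)=CC1=O
A6 | alternative 3 | 6-(benzyloxy)-2-[5-(benzyloxy)-2,4-dimethoxyphenyl]-3-hydroxy-7-methoxy-4H-chromen-4-one | COc1cc(OC)c(-c2oc3cc(OC)c(OCc4ccccc4)cc3c(=O)c2O)cc1OCc1ccccc1
A7 | alternative 3 | methyl 2-[4-(benzyloxy)-2-formyl-5-methoxyphenoxy]-2-[5-(benzyloxy)-2,4-dimethoxyphenyl]acetate (racemic) | COC(=O)C(Oc1cc(OC)c(OCc2ccccc2)cc1C=O)c1cc(OCc2ccccc2)c(OC)cc1OC
A8 | alternative 3 | 1,3,4-triphenyl-1,2,4-triazol-5-ylidene | [C]1N(c2ccccc2)N=C(c2ccccc2)N1c1ccccc1
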